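The ten-membered carbocycle is closed last but one, at the bond between C7 (the ring carbon bearing the isopropenyl group) and C8 (the allylic CH2 of the C9=C10 enoate). The step exploits two latent functions: C7 is the α-carbon of a methyl ketone (isopropenyl = acetyl plus CH2), and C8–C9–C10 is an ester-substituted π-allyl unit. A Pd-catalysed intramolecular allylic alkylation of a regio- and geometry-defined silyl enol ether by an allylic carbonate forms C7–C8, closes the ring and sets C7 under ligand control. Its precursor is an acyclic chain that already carries the Sharpless-derived epoxide, both esters and the E-enoate; Tebbe methylenation then gives the target.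

Key step: step 15

Remark on labels: atoms are labelled as in a germacrane (ring C1–C10; epoxide C3–C4; C5 acetoxy; C7 isopropenyl; C14 ester carbon on C10; C15 the CH2O on C4); descriptors quoted as (3R,4S,5S) refer to these labels.
Remark on materials: 1, 2, 5, 7, 13, 16 and 21 are taken as purchasable.

Step 1
Reactants: 1 methyl (triphenylphosphoranylidene)acetate; 2 4-iodobut-1-yne
Product: 4 methyl 2-(triphenylphosphoranylidene)hex-5-ynoate, via phosphonium iodide 3 (not isolated)
Conditions: 1 (2.0 equiv), EtOAc, reflux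
Reagents that add atoms: none
Why: C-alkylation of the stabilised ylide by the primary iodide gives salt 3, which a second equivalent of 1 deprotonates (ylide alkylation–transylidation); no stereocenter is formed.

Step 2
Reactants: 4; 5 (tert-butyldimethylsilyloxy)acetaldehyde
Product: 6 methyl (2E)-2-(but-3-yn-1-yl)-4-[(tert-butyldimethylsilyl)oxy]but-2-enoate
Conditions: toluene, 80 °C
Reagents that add atoms: none
Why: Wittig olefination with an α-substituted stabilised ylide is E-selective, placing C8 (CH2OTBS) trans to the ester and cis to C1, the C9=C10 geometry of the target.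

Step 3
Reactants: 6; 7 (E)-but-2-enal
Product: 9 methyl (2E)-4-[(tert-butyldimethylsilyl)oxy]-2-[(5S,6E)-5-hydroxyoct-6-en-3-yn-1-yl]but-2-enoate, via methylzinc acetylide 8 (not isolated)
Conditions: Me2Zn (3 equiv), (R,R)-ProPhenol (20 mol%), Ph3PO (40 mol%), toluene, 4 °C; aq. NH4Cl
Reagents that add atoms: none
Why: Zinc–ProPhenol asymmetric alkynylation adds acetylide 8 1,2 to the enal and sets the C5 carbinol (S) by reagent control; the ligand antipode named is the one taken to correspond to the S carbinol, and the other antipode is used if the facial sense proves opposite.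

Step 4
Reactants: 9
Product: 10 methyl (2E)-4-[(tert-butyldimethylsilyl)oxy]-2-[(3Z,5S,6E)-5-hydroxy-4-(tributylstannyl)octa-3,6-dien-1-yl]but-2-enoate
Conditions: Bu3SnH (1.1 equiv), [Cp*RuCl]4 (2.5 mol%), CH2Cl2, rt
Reagents that add atoms: tributyltin hydride, CCCC[SnH](CCCC)CCCC
Why: Ruthenium-catalysed trans-hydrostannation directed by the free propargylic hydroxyl places tin on C4 and hydrogen trans on C3, so the C2 chain lies cis to tin, the position later taken by C15.

Step 5
Reactants: 10
Product: 11 methyl (2E)-4-[(tert-butyldimethylsilyl)oxy]-2-[(3Z,5S,6E)-5-hydroxy-4-iodoocta-3,6-dien-1-yl]but-2-enoate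
Conditions: I2, CH2Cl2, 0 °C
Reagents that add atoms: iodine, II
Why: Iododestannylation (tin–iodine exchange) proceeds with retention of alkene geometry.

Step 6
Reactants: 11
Product: 12 methyl (2E)-4-[(tert-butyldimethylsilyl)oxy]-2-[(3Z,5S,6E)-4-iodo-5-[(triethylsilyl)oxy]octa-3,6-dien-1-yl]but-2-enoate
Conditions: Et3SiCl, imidazole, CH2Cl2, 0 °C
Reagents that add atoms: chlorotriethylsilane, CC[Si](Cl)(CC)CC
Why: Silyl ether formation masks the C5 hydroxyl so that it cannot direct the later titanium epoxidation to the propenyl alkene.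

Step 7
Reactants: 12; 13 (tributylstannyl)methanol
Product: 14 methyl (2E)-4-[(tert-butyldimethylsilyl)oxy]-2-[(3E,5S,6E)-4-(hydroxymethyl)-5-[(triethylsilyl)oxy]octa-3,6-dien-1-yl]but-2-enoate
Conditions: Pd(PPh3)4 (10 mol%), dioxane, 90 °C
Reagents that add atoms: none
Why: Stille–Kosugi hydroxymethylation couples the alkenyl iodide with the α-hydroxymethyl stannane at zerovalent palladium with retention of geometry, giving the C15 allylic alcohol as the only free hydroxyl.

Step 8
Reactants: 14
Product: 15 (3R,4S,5S)-epoxy alcohol: methyl (2E)-4-[(tert-butyldimethylsilyl)oxy]-2-{2-[(2R,3S)-3-(hydroxymethyl)-3-{(1S,2E)-1-[(triethylsilyl)oxy]but-2-en-1-yl}oxiran-2-yl]ethyl}but-2-enoate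
Conditions: Ti(OiPr)4, L-(+)-diisopropyl tartrate, t-BuOOH (decane), 4 Å MS, CH2Cl2, −20 °C
Reagents that add atoms: tert-butyl hydroperoxide, CC(C)(C)OO
Why: Sharpless asymmetric epoxidation: the titanium L-(+)-tartrate complex delivers oxygen to the face that gives the (3R,4S) epoxide (reagent control by the tartrate mnemonic, C2 and C15 staying cis), and the propenyl and enoate alkenes, lacking a free allylic hydroxyl, are not epoxidised.

Step 9
Reactants: 15; 16 (R)-2-methylbutanoic acid
Product: 17 (3R,4S,5S)-epoxy ester: methyl (2E)-4-[(tert-butyldimethylsilyl)oxy]-2-{2-[(2R,3S)-3-({[(2R)-2-methylbutanoyl]oxy}methyl)-3-{(1S,2E)-1-[(triethylsilyl)oxy]but-2-en-1-yl}oxiran-2-yl]ethyl}but-2-enoate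
Conditions: N,N'-diisopropylcarbodiimide, DMAP (cat.), CH2Cl2, 0 °C
Reagents that add atoms: none
Why: Steglich esterification of the single free (primary) hydroxyl installs the (R)-2-methylbutanoate without touching its α-stereocenter.

Step 10
Reactants: 17
Product: 18 (3R,4R,5S)-diol: methyl (2E)-4-hydroxy-2-{2-[(2R,3R)-3-[(1S,2E)-1-hydroxybut-2-en-1-yl]-3-({[(2R)-2-methylbutanoyl]oxy}methyl)oxiran-2-yl]ethyl}but-2-enoate
Conditions: HF·pyridine, pyridine, THF, 0 °C to rt
Reagents that add atoms: none
Why: Buffered fluoride cleavage of silyl ethers removes the TES and the primary TBS group together, epoxide and esters being stable to HF·pyridine (the C4 descriptor changes only through CIP priorities).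

Step 11
Reactants: 18
Product: 19 (3R,4R,5S)-carbonate: methyl (2E)-2-{2-[(2R,3R)-3-[(1S,2E)-1-hydroxybut-2-en-1-yl]-3-({[(2R)-2-methylbutanoyl]oxy}methyl)oxiran-2-yl]ethyl}-4-[(methoxycarbonyl)oxy]but-2-enoate
Conditions: ClCO2Me (1.1 equiv), pyridine, CH2Cl2, −30 °C
Reagents that add atoms: methyl chloroformate, COC(=O)Cl
Why: Chemoselective carbonate formation: the unhindered primary allylic C8 hydroxyl reacts far faster than the secondary C5 hydroxyl flanked by the quaternary epoxide carbon.

Step 12
Reactants: 19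
Product: 20 (3R,4S,5S)-acetate: methyl (2E)-2-{2-[(2R,3S)-3-[(1S,2E)-1-acetoxybut-2-en-1-yl]-3-({[(2R)-2-methylbutanoyl]oxy}methyl)oxiran-2-yl]ethyl}-4-[(methoxycarbonyl)oxy]but-2-enoate
Conditions: Ac2O, pyridine, DMAP (cat.), CH2Cl2, 0 °C
Reagents that add atoms: acetic anhydride, CC(=O)OC(C)=O
Why: DMAP-catalysed acetylation of the remaining secondary hydroxyl gives the C5 acetate of the target.

Step 13
Reactants: 20; 21 but-3-en-2-one
Product: 22 (3R,4S,5S)-enone: methyl (2E)-2-{2-[(2R,3S)-3-[(1S,2E)-1-acetoxy-4-oxopent-2-en-1-yl]-3-({[(2R)-2-methylbutanoyl]oxy}methyl)oxiran-2-yl]ethyl}-4-[(methoxycarbonyl)oxy]but-2-enoate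
Conditions: 21 (5 equiv), second-generation Hoveyda–Grubbs catalyst (5–10 mol%), CH2Cl2, 40 °C
Reagents that add atoms: none
Why: Olefin cross-metathesis of the disubstituted propenyl group with the electron-poor partner 21 should give the E-enone with loss of propene, the trisubstituted enoate being inert to the ruthenium carbene.

Step 14
Reactants: 22
Product: 23 (3R,4S,5S)-silyl enol ether: methyl (2E)-2-{2-[(2R,3S)-3-{(1S,3Z)-1-acetoxy-4-[(triethylsilyl)oxy]pent-3-en-1-yl}-3-({[(2R)-2-methylbutanoyl]oxy}methyl)oxiran-2-yl]ethyl}-4-[(methoxycarbonyl)oxy]but-2-enoate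
Conditions: Et3SiH (1.2 equiv), RhCl(PPh3)3 (2 mol%), THF, 40 °C
Reagents that add atoms: triethylsilane, CC[SiH](CC)CC
Why: Rhodium-catalysed 1,4-hydrosilylation of the s-cis enone delivers hydride to C6 and silicon to oxygen, so the enol ether forms regiospecifically at C7=C11 and mainly as the Z isomer, while the α-branched trisubstituted enoate is not reduced.

Step 15
Reactants: 23
Product: 24 methyl (1S,2S,4S,6E,10R)-2-acetoxy-4-acetyl-1-({[(2R)-2-methylbutanoyl]oxy}methyl)-11-oxabicyclo[8.1.0]undec-6-ene-7-carboxylate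
Conditions: Pd2(dba)3·CHCl3 (5 mol%), DACH-phenyl Trost ligand (12 mol%) in the antipode that leads to the 7S ketone, Bu4N[Ph3SiF2] (10 mol%), THF, 0.002 M by syringe-pump addition, 25 to 40 °C
Reagents that add atoms: none
Why: Zerovalent palladium bound to the chiral diphosphine ionises the allylic carbonate to a cationic π-allyl complex spanning C8–C9–C10 and, after loss of CO2, methoxide (started by the fluoride initiator) cleaves the Si–O bond to release the Z-configured C7 ketone enolate, which attacks the unsubstituted terminus C8 from outside the metal. The closest known reactions are the Tsuji allylation of silyl enol ethers with allylic carbonates, the asymmetric Tsuji–Trost alkylation of acyclic ketone enolates of defined geometry, and Tsuji–Trost macrocyclisation. The ring closes as a ten-membered carbocycle by C-allylation at the allyl terminus distal to the ester, so C9=C10 becomes endocyclic and keeps its E geometry from 23 because capture should outrun syn/anti exchange. The single new stereocenter, C7 (S), is set by facial discrimination of the geometry-defined enolate in the chiral pocket of the ligand, reinforced or opposed by the C3–C5 stereotriad. The step needs C8 over C10 attack (secured by the quaternary, ester-bearing C10), C- over O-allylation (O-allylation is reversible under palladium) and ring closure over oligomerisation (high dilution, plus the turn imposed by the cis C8/C1 pair on C9=C10 and by the trans-epoxide).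

Step 16
Reactants: 24
Product: 25 methyl (1S,2S,4S,6E,10R)-2-acetoxy-1-({[(2R)-2-methylbutanoyl]oxy}methyl)-4-(prop-1-en-2-yl)-11-oxabicyclo[8.1.0]undec-6-ene-7-carboxylate (target)
Conditions: Cp2Ti(μ-Cl)(μ-CH2)AlMe2 (Tebbe reagent, 1.2 equiv), pyridine, THF/toluene, −40 to 0 °C
Reagents that add atoms: Tebbe reagent, C=[Ti](C1C=CC=C1)C1C=CC=C1.C[Al](C)Cl
Why: Tebbe methylenation (titanium methylidene, oxatitanacyclobutane) converts the ketone into the isopropenyl group under non-basic conditions that should not epimerise C7 and, at low temperature, discriminates the ketone from the three esters.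

Compound list
1 | methyl (triphenylphosphoranylidene)acetate | COC(=O)C=P(c1ccccc1)(c1ccccc1)c1ccccc1 | starting material
2 | 4-iodobut-1-yne | C#CCCI | starting material
3 | (1-methoxy-1-oxohex-5-yn-2-yl)triphenylphosphonium iodide | COC(=O)C(CCC#C)[P+](c1ccccc1)(c1ccccc1)c1ccccc1.[I-] | intermediate
4 | methyl 2-(triphenylphosphoranylidene)hex-5-ynoate | COC(=O)C(CCC#C)=P(c1ccccc1)(c1ccccc1)c1ccccc1 | intermediate
5 | (tert-butyldimethylsilyloxy)acetaldehyde | O=CCO[Si](C)(C)C(C)(C)C | starting material
6 | methyl (2E)-2-(but-3-yn-1-yl)-4-[(tert-butyldimethylsilyl)oxy]but-2-enoate | C#CCC/C(=C\CO[Si](C)(C)C(C)(C)C)C(=O)OC | intermediate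
7 | (E)-but-2-enal | C/C=C/C=O | starting material
8 | methylzinc acetylide of 6 | C[Zn]C#CCC/C(=C\CO[Si](C)(C)C(C)(C)C)C(=O)OC | intermediate
9 | (5S)-propargylic alcohol | CC(C)(C)[Si](C)(C)OC/C=C(/C(=O)OC)CCC#C[C@@H](O)/C=C/C | intermediate
10 | (3Z,5S)-alkenylstannane | CC(C)(C)[Si](C)(C)OC/C=C(/C(=O)OC)CC/C=C(\[Sn](CCCC)(CCCC)CCCC)[C@@H](O)/C=C/C | intermediate
11 | (3Z,5S)-alkenyl iodide | CC(C)(C)[Si](C)(C)OC/C=C(/C(=O)OC)CC/C=C(\I)[C@@H](O)/C=C/C | intermediate
12 | (3Z,5S)-alkenyl iodide TES ether | CC(C)(C)[Si](C)(C)OC/C=C(/C(=O)OC)CC/C=C(\I)[C@@H](O[Si](CC)(CC)CC)/C=C/C | intermediate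
13 | (tributylstannyl)methanol | OC[Sn](CCCC)(CCCC)CCCC | starting material
14 | (3E,5S)-allylic alcohol | CC(C)(C)[Si](C)(C)OC/C=C(/C(=O)OC)CC/C=C(\CO)[C@@H](O[Si](CC)(CC)CC)/C=C/C | intermediate
15 | (3R,4S,5S)-epoxy alcohol | CC(C)(C)[Si](C)(C)OC/C=C(/C(=O)OC)CC[C@H]1O[C@]1(CO)[C@@H](O[Si](CC)(CC)CC)/C=C/C | intermediate
16 | (R)-2-methylbutanoic acid | CC[C@@H](C)C(=O)O | starting material
17 | (3R,4S,5S)-epoxy 2-methylbutanoate with TES and TBS ethers | CC(C)(C)[Si](C)(C)OC/C=C(/C(=O)OC)CC[C@H]1O[C@]1(COC(=O)[C@H](C)CC)[C@@H](O[Si](CC)(CC)CC)/C=C/C | intermediate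
18 | (3R,4R,5S)-diol | OC/C=C(/C(=O)OC)CC[C@H]1O[C@]1(COC(=O)[C@H](C)CC)[C@@H](O)/C=C/C | intermediate
19 | (3R,4R,5S)-C8 methyl carbonate | COC(=O)OC/C=C(/C(=O)OC)CC[C@H]1O[C@]1(COC(=O)[C@H](C)CC)[C@@H](O)/C=C/C | intermediate
20 | (3R,4S,5S)-C5 acetate | COC(=O)OC/C=C(/C(=O)OC)CC[C@H]1O[C@]1(COC(=O)[C@H](C)CC)[C@@H](OC(C)=O)/C=C/C | intermediate
21 | but-3-en-2-one | CC(=O)C=C | starting material
22 | (3R,4S,5S)-enone | COC(=O)OC/C=C(/C(=O)OC)CC[C@H]1O[C@]1(COC(=O)[C@H](C)CC)[C@@H](OC(C)=O)/C=C/C(C)=O | intermediate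
23 | (3R,4S,5S)-(Z)-triethylsilyl enol ether | COC(=O)OC/C=C(/C(=O)OC)CC[C@H]1O[C@]1(COC(=O)[C@H](C)CC)[C@@H](OC(C)=O)C/C=C(/C)O[Si](CC)(CC)CC | intermediate
24 | (3R,4S,5S,7S)-macrocyclic methyl ketone | CC(=O)[C@H]1C/C=C(/C(=O)OC)CC[C@H]2O[C@]2(COC(=O)[C@H](C)CC)[C@@H](OC(C)=O)C1 | intermediate
25 | CNP0352790.1 | C=C(C)[C@H]1C/C=C(/C(=O)OC)CC[C@H]2O[C@]2(COC(=O)[C@H](C)CC)[C@@H](OC(C)=O)C1 | target

Total step count: 16. Longest linear sequence: 16 steps (1 and 2 through 25).

Steps most likely to fail

Step 15. The ten-membered closure may lose to β-hydride elimination of the π-allyl complex to a diene, to oligomerisation, to acetyl transfer from the C5 acetate to the free enolate or methoxide, or it may give poor facial selectivity at C7. The fallback sets out from 23 and returns at 24, forming the same C7–C8 bond with a stabilised carbanion. Sulfenylation of 23 with PhSCl (CH2Cl2, −78 °C) should give the α-phenylthio ketone F1. Oxidation with mCPBA (2 equiv, 0 °C) gives the β-keto sulfone F2. A base-free Tsuji–Trost macrocyclisation (Pd(PPh3)4, dppe, THF, 0.002 M, 60 °C; the methoxide released from the carbonate deprotonates the sulfone) gives the ring-closed β-keto sulfone F3. Reductive desulfonylation with SmI2 (THF/MeOH, −78 °C) gives 24, whose C7 epimers would be equilibrated with DBU and separated.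

Step 8. The Z-substituted, α-branched allylic alcohol may be epoxidised slowly or with poor facial selectivity if the C5 stereocenter is mismatched with the tartrate. The fallback sets out from 14 and returns at 22, replacing the hydroxyl-directed titanium epoxidation by a catalyst-controlled dioxirane epoxidation. Esterification of 14 with 16 (carbodiimide, DMAP) gives the allylic 2-methylbutanoate F4. Cross-metathesis with 21 gives the enone F5, which leaves C3=C4 as the only electron-rich alkene. Shi epoxidation (D-fructose-derived ketone, Oxone, K2CO3, MeCN/dimethoxymethane, 0 °C) gives the epoxide F6. HF·pyridine gives the diol F7, ClCO2Me/pyridine gives the C8 carbonate F8, and acetylation gives 22.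

Step 16. Methylenation may lose chemoselectivity between the ketone and the three esters, or the aluminium Lewis acid may open the epoxide. The fallback sets out from 24 and returns at 25 by a two-stage Peterson olefination. Me3SiCH2Li/CeCl3 (THF, −78 °C) adds to the ketone to give the β-hydroxysilane F9, and HF·pyridine (MeCN, 0 °C) eliminates it to 25.

Further compounds
F1 | step 15 | C7 phenylthio methyl ketone from 23 | COC(=O)OC/C=C(/C(=O)OC)CC[C@H]1O[C@]1(COC(=O)[C@H](C)CC)[C@@H](OC(C)=O)CC(Sc1ccccc1)C(C)=O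
F2 | step 15 | C7 phenylsulfonyl methyl ketone (β-keto sulfone) | COC(=O)OC/C=C(/C(=O)OC)CC[C@H]1O[C@]1(COC(=O)[C@H](C)CC)[C@@H](OC(C)=O)CC(C(C)=O)S(=O)(=O)c1ccccc1
F3 | step 15 | ring-closed 7-acetyl-7-(phenylsulfonyl) macrocycle | CC(=O)C1(S(=O)(=O)c2ccccc2)C/C=C(/C(=O)OC)CC[C@H]2O[C@]2(COC(=O)[C@H](C)CC)[C@@H](OC(C)=O)C1
F4 | step 8 | (R)-2-methylbutanoate of 14 | CC(C)(C)[Si](C)(C)OC/C=C(/C(=O)OC)CC/C=C(\COC(=O)[C@H](C)CC)[C@@H](O[Si](CC)(CC)CC)/C=C/C
F5 | step 8 | enone from F4 | CC(C)(C)[Si](C)(C)OC/C=C(/C(=O)OC)CC/C=C(\COC(=O)[C@H](C)CC)[C@@H](O[Si](CC)(CC)CC)/C=C/C(C)=O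
F6 | step 8 | (3R,4S)-epoxide of F5 | CC(C)(C)[Si](C)(C)OC/C=C(/C(=O)OC)CC[C@H]1O[C@]1(COC(=O)[C@H](C)CC)[C@@H](O[Si](CC)(CC)CC)/C=C/C(C)=O
F7 | step 8 | desilylated diol enone | OC/C=C(/C(=O)OC)CC[C@H]1O[C@]1(COC(=O)[C@H](C)CC)[C@@H](O)/C=C/C(C)=O
F8 | step 8 | C8 methyl carbonate of F7 | COC(=O)OC/C=C(/C(=O)OC)CC[C@H]1O[C@]1(COC(=O)[C@H](C)CC)[C@@H](O)/C=C/C(C)=O
F9 | step 16 | β-hydroxysilane from 24 | C[Si](C)(C)CC(C)(O)[C@H]1C/C=C(/C(=O)OC)CC[C@H]2O[C@]2(COC(=O)[C@H](C)CC)[C@@H](OC(C)=O)C1
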